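**Retrosynthetic overview**
1. The strategy rests on C6 of ring A. It carries the chiral lavandulyl CH2 and lies between the two oxygen-bearing carbons C5 and C7. C6 and C7 are therefore read as the α-carbon and carbonyl of a chiral ester, placed between a methyl group (future C8) and an ester (future C5) that sit ortho on pyranone ring C.
2. Key disconnections are C7–C8 (lateral Claisen acylation) and C5–C6 (Dieckmann-type closure), both made in one flask. Connectivity, not selectivity on a phloroglucinol, then decides 6- versus 8-substitution.
3. The chiral ester comes from (R)-lavandulol, made by auxiliary-controlled deconjugative prenylation of a senecioyl imide. It is homologated through the iodide, a malonate alkylation and a Krapcho reaction.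
4. The pyranone comes from 2,4-dihydroxybenzaldehyde by way of a MOM-protected arylpropiolic acid, C-acylation of methyl acetoacetate and 6-endo oxa-Michael closure.
5. Ring order: ring B is bought, ring C is closed first and ring A is closed last. The two MOM groups are removed at the end.

Key step: step 12

Remark on the chemistry: flavone numbering (O1, C2–C4, C4a, C5–C8, C8a) is used for the future ring atoms. The R descriptor of lavandulol and the S descriptor of the target describe the same spatial arrangement. Only the CIP ranking of the neighbouring groups changes.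

Step 1
Reactants: 1 (R)-4-benzyloxazolidin-2-one; 2 3-methylbut-2-enoyl chloride (senecioyl chloride)
Product: 4 (R)-4-benzyl-3-(3-methylbut-2-enoyl)oxazolidin-2-one, via N-lithio auxiliary 3 (not isolated)
Conditions: n-BuLi (1.0 equiv), THF, −78 °C; then 2, −78 → 0 °C
Reagents that add atoms: none
Why: N-acylation of the lithiated carbamate nitrogen with an acid chloride is the standard way to load an oxazolidinone auxiliary, and at low temperature the senecioyl double bond should stay conjugated.

Step 2
Reactants: 4 (R)-4-benzyl-3-(3-methylbut-2-enoyl)oxazolidin-2-one; 5 prenyl bromide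
Product: 7 (R)-4-benzyl-3-[(R)-5-methyl-2-(prop-1-en-2-yl)hex-4-enoyl]oxazolidin-2-one, via sodium dienolate 6 (not isolated)
Conditions: NaN(SiMe3)2 (1.1 equiv), THF, −78 °C; then 5 (2 equiv), −78 → −30 °C; NH4Cl quench at low temperature
Reagents that add atoms: none
Why: γ-deprotonation of the s-cis imide gives the chelated (Z)-dienolate 6, which in an Evans-type asymmetric alkylation reacts at its α-carbon (deconjugative alkylation) on the face away from the benzyl group of the (R)-auxiliary, and this sets the (R)-stereocentre.

Step 3
Reactants: 7 (R)-4-benzyl-3-[(R)-5-methyl-2-(prop-1-en-2-yl)hex-4-enoyl]oxazolidin-2-one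
Product: 8 (R)-lavandulol, (2R)-5-methyl-2-(prop-1-en-2-yl)hex-4-en-1-ol
Conditions: LiBH4 (1.5 equiv), H2O (1.5 equiv), Et2O, 0 °C
Reagents that add atoms: none
Why: reductive cleavage of an N-acyl oxazolidinone with LiBH4 attacks the exocyclic imide carbonyl, leaves the isolated alkenes and the α-centre untouched, and returns the auxiliary.

Step 4
Reactants: 8 (R)-lavandulol
Product: 9 (R)-lavandulyl iodide, (3R)-3-(iodomethyl)-2,6-dimethylhepta-1,5-diene
Conditions: I2, PPh3, imidazole, CH2Cl2, 0 °C → rt
Reagents that add atoms: iodine, [I][I]
Why: the Appel-type iodination displaces the oxyphosphonium group by SN2 at the primary carbon, so the neighbouring stereocentre is not involved and the buffered medium spares both alkenes.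

Step 5
Reactants: 9 (R)-lavandulyl iodide; 10 dimethyl malonate
Product: 12 dimethyl 2-[(2S)-5-methyl-2-(prop-1-en-2-yl)hex-4-en-1-yl]propanedioate, via sodium malonate 11 (not isolated)
Conditions: NaH (1.5 equiv), 10 (1.6 equiv), THF–DMF, 0 °C; then 9, 60 °C
Reagents that add atoms: none
Why: in this malonic ester alkylation the soft, weakly basic malonate anion should substitute the primary iodide by SN2 faster than it eliminates despite the β-branch, and the centre is untouched (its descriptor becomes S by CIP ranking only).

Step 6
Reactants: 12 dimethyl 2-[(2S)-5-methyl-2-(prop-1-en-2-yl)hex-4-en-1-yl]propanedioate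
Product: 13 methyl (R)-7-methyl-4-(prop-1-en-2-yl)oct-6-enoate
Conditions: LiCl (2 equiv), H2O (2 equiv), DMSO, 150 °C
Reagents that add atoms: none
Why: Krapcho demethoxycarbonylation removes one ester under neutral halide conditions, at a temperature that should stay below the onset of Cope rearrangement of the 1,5-diene, which would in any case be uphill.

Step 7
Reactants: 14 2,4-dihydroxybenzaldehyde
Product: 15 2,4-bis(methoxymethoxy)benzaldehyde
Conditions: NaH (2.4 equiv), MOMCl (2.6 equiv), DMF, 0 °C → rt
Reagents that add atoms: chloromethyl methyl ether, COCCl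
Why: Williamson-type O-alkylation of the preformed bis-phenoxide also caps the hydrogen-bonded 2-hydroxyl, and the resulting acetals tolerate every basic step that follows.

Step 8
Reactants: 15 2,4-bis(methoxymethoxy)benzaldehyde
Product: 16 1-(2,2-dibromoethenyl)-2,4-bis(methoxymethoxy)benzene
Conditions: CBr4 (2 equiv), PPh3 (4 equiv), Et3N (1 equiv), CH2Cl2, 0 °C
Reagents that add atoms: carbon tetrabromide, BrC(Br)(Br)Br
Why: this first stage of the Corey–Fuchs homologation is a Wittig-type dibromoolefination of an aromatic aldehyde, and the amine buffer keeps traces of HBr away from the MOM acetals.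

Step 9
Reactants: 16 1-(2,2-dibromoethenyl)-2,4-bis(methoxymethoxy)benzene
Product: 18 3-[2,4-bis(methoxymethoxy)phenyl]propiolic acid, via lithium alkynide 17 (not isolated)
Conditions: n-BuLi (2.1 equiv), THF, −78 → −20 °C; CO2 (dry gas), −78 → 0 °C; cold 1 M HCl to pH 3
Reagents that add atoms: carbon dioxide, O=C=O
Why: in the second Corey–Fuchs stage, bromine–lithium exchange, α-elimination with 1,2-shift and deprotonation give alkynide 17, which CO2 carboxylates, while the low temperature and the limited amount of n-BuLi should prevent ortho-lithiation between the two MOM ethers.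

Step 10
Reactants: 18 3-[2,4-bis(methoxymethoxy)phenyl]propiolic acid; 19 methyl acetoacetate
Product: 22 methyl 2-acetyl-5-[2,4-bis(methoxymethoxy)phenyl]-3-oxopent-4-ynoate (largely enolised), via acid chloride 20 (not isolated), via chloromagnesium enolate 21 (not isolated)
Conditions: 18, 1-chloro-N,N,2-trimethylprop-1-en-1-amine (1.1 equiv), CH2Cl2, 0 °C; added to 19, MgCl2 (1 equiv), pyridine (2 equiv), CH2Cl2, 0 °C → rt
Reagents that add atoms: none
Why: C-acylation of the magnesium-chelated β-keto ester enolate (soft enolisation with MgCl2 and pyridine) by an acid chloride is reliable, and the chloroenamine makes the acid chloride without releasing HCl, so the MOM acetals should survive.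

Step 11
Reactants: 22 methyl 2-acetyl-5-[2,4-bis(methoxymethoxy)phenyl]-3-oxopent-4-ynoate
Product: 23 methyl 6-[2,4-bis(methoxymethoxy)phenyl]-2-methyl-4-oxo-4H-pyran-3-carboxylate
Conditions: Et3N (1 equiv), MeCN, 40 °C
Reagents that add atoms: none
Why: the 6-endo-dig oxa-Michael addition of the acetyl enol oxygen to the aryl-bearing β-carbon of the ynone is the classical γ-pyranone synthesis from alkynoyl 1,3-dicarbonyl compounds, and a non-nucleophilic base in an aprotic solvent avoids retro-Claisen loss of the acetyl group.

Step 12
Reactants: 23 methyl 6-[2,4-bis(methoxymethoxy)phenyl]-2-methyl-4-oxo-4H-pyran-3-carboxylate; 13 methyl (R)-7-methyl-4-(prop-1-en-2-yl)oct-6-enoate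
Product: 26 2-[2,4-bis(methoxymethoxy)phenyl]-5,7-dihydroxy-6-[(2S)-5-methyl-2-(prop-1-en-2-yl)hex-4-en-1-yl]-4H-chromen-4-one, via lateral lithium anion 24 (not isolated), via acylated ketone 25 (not isolated)
Conditions: 23, LiN(i-Pr)2 (1.1 equiv), THF, −78 °C; 13 (1.1 equiv), −78 → 0 °C until 13 is consumed; recool to −78 °C, LiN(i-Pr)2 (3.5 equiv), → rt; AcOH quench
Reagents that add atoms: none
Why: Proposed new method: LiN(i-Pr)2 removes a proton from the C2 methyl of 23, which the ring carbonyl and the C3 ester acidify vinylogously, and the exocyclic carbanion 24 adds to the ester carbonyl of 13 and expels methoxide (C7–C8 bond), the released LiOMe holding ketone 25 as its enolate between C7 and C8a. The second charge of amide is held back until 13 is consumed so that it cannot enolise that ester; it then deprotonates the other α-carbon (future C6), and this more basic end of the 1,3-dianion attacks the neighbouring C3 ester in a 6-exo-trig Dieckmann-type closure (C5–C6 bond) that forms carbocyclic ring A, after which loss of the second methoxide and enolisation give the 5,7-diphenoxide as the thermodynamic sink. The closest known reaction type is the condensation of laterally lithiated ortho-toluates with esters followed by Claisen closure to naphthalene-1,3-diols, taken together with the known lateral lithiation of 2-methyl-4-pyranones, and the sequence has not been shown on a 2-methyl-4-pyranone-3-carboxylate. No stereocentre is created, and the existing one lies γ to the ester carbonyl of 13, out of reach of the base. The step needs closure through carbon rather than oxygen and deprotonation only at the lateral methyl, and three factors should secure this: the ortho arrangement of methyl and ester on the rigid ring, the higher reactivity of the carbon terminus of the dianion, and the reversibility of enol-lactone formation in the presence of LiOMe as against irreversible aromatisation. The side chain ends at C6 and not C8 by connectivity alone, because the chain-bearing carbon can only end up between C5 and C7.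

Step 13
Reactants: 26 2-[2,4-bis(methoxymethoxy)phenyl]-5,7-dihydroxy-6-[(2S)-5-methyl-2-(prop-1-en-2-yl)hex-4-en-1-yl]-4H-chromen-4-one
Product: 27 2-(2,4-dihydroxyphenyl)-5,7-dihydroxy-6-[(2S)-5-methyl-2-(prop-1-en-2-yl)hex-4-en-1-yl]-4H-chromen-4-one (CNP0249603.1)
Conditions: HCl (dilute, about 0.3 M in MeOH), rt → 40 °C, monitored and stopped at full conversion
Reagents that add atoms: none
Why: acid-catalysed acetal exchange with methanol should cleave the phenolic MOM ethers faster than the alkenes are protonated, as in the deprotection of prenylated polyphenols, and the stereocentre takes no part.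

**Compound list**
1 | (R)-4-benzyloxazolidin-2-one | O=C1OC[C@@H](Cc2ccccc2)N1 | starting material
2 | 3-methylbut-2-enoyl chloride | CC(C)=CC(Cl)=O | starting material
3 | N-lithio-(R)-4-benzyloxazolidin-2-one | [Li]N1C(=O)OC[C@H]1Cc1ccccc1 | intermediate (not isolated)
4 | (R)-4-benzyl-3-(3-methylbut-2-enoyl)oxazolidin-2-one | CC(C)=CC(=O)N1C(=O)OC[C@H]1Cc1ccccc1 | intermediate
5 | prenyl bromide | CC(C)=CCBr | starting material
6 | sodium (Z)-dienolate of 4 | C=C(C)/C=C(\[O-])N1C(=O)OC[C@H]1Cc1ccccc1.[Na+] | intermediate (not isolated)
7 | (R)-4-benzyl-3-[(R)-5-methyl-2-(prop-1-en-2-yl)hex-4-enoyl]oxazolidin-2-one | C=C(C)[C@@H](CC=C(C)C)C(=O)N1C(=O)OC[C@H]1Cc1ccccc1 | intermediate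
8 | (R)-lavandulol | C=C(C)[C@@H](CC=C(C)C)CO | intermediate
9 | (R)-lavandulyl iodide | C=C(C)[C@@H](CC=C(C)C)CI | intermediate
10 | dimethyl malonate | COC(=O)CC(=O)OC | starting material
11 | sodium dimethyl malonate | COC(=O)[CH-]C(=O)OC.[Na+] | intermediate (not isolated)
12 | dimethyl 2-[(2S)-5-methyl-2-(prop-1-en-2-yl)hex-4-en-1-yl]propanedioate | C=C(C)[C@@H](CC=C(C)C)CC(C(=O)OC)C(=O)OC | intermediate
13 | methyl (R)-7-methyl-4-(prop-1-en-2-yl)oct-6-enoate | C=C(C)[C@@H](CC=C(C)C)CCC(=O)OC | intermediate
14 | 2,4-dihydroxybenzaldehyde | O=Cc1ccc(O)cc1O | starting material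
15 | 2,4-bis(methoxymethoxy)benzaldehyde | O=Cc1ccc(OCOC)cc1OCOC | intermediate
16 | 1-(2,2-dibromoethenyl)-2,4-bis(methoxymethoxy)benzene | BrC(Br)=Cc1ccc(OCOC)cc1OCOC | intermediate
17 | lithium [2,4-bis(methoxymethoxy)phenyl]acetylide | [Li]C#Cc1ccc(OCOC)cc1OCOC | intermediate (not isolated)
18 | 3-[2,4-bis(methoxymethoxy)phenyl]propiolic acid | OC(=O)C#Cc1ccc(OCOC)cc1OCOC | intermediate
19 | methyl acetoacetate | CC(=O)CC(=O)OC | starting material
20 | 3-[2,4-bis(methoxymethoxy)phenyl]propioloyl chloride | O=C(Cl)C#Cc1ccc(OCOC)cc1OCOC | intermediate (not isolated)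
21 | chloromagnesium (Z)-enolate of methyl acetoacetate | COC(=O)/C=C(/C)O[Mg]Cl | intermediate (not isolated)
22 | methyl 2-acetyl-5-[2,4-bis(methoxymethoxy)phenyl]-3-oxopent-4-ynoate (drawn as the keto form; the central carbon is configurationally labile) | COC(=O)C(C(C)=O)C(=O)C#Cc1ccc(OCOC)cc1OCOC | intermediate
23 | methyl 6-[2,4-bis(methoxymethoxy)phenyl]-2-methyl-4-oxo-4H-pyran-3-carboxylate | COC(=O)c1c(C)oc(-c2ccc(OCOC)cc2OCOC)cc1=O | intermediate
24 | lateral lithium anion of 23 (drawn carbon-bound) | [Li]Cc1oc(-c2ccc(OCOC)cc2OCOC)cc(=O)c1C(=O)OC | intermediate (not isolated)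
25 | methyl 6-[2,4-bis(methoxymethoxy)phenyl]-2-[(5R)-8-methyl-2-oxo-5-(prop-1-en-2-yl)non-7-en-1-yl]-4-oxo-4H-pyran-3-carboxylate (present as lithium enolates, drawn neutral) | C=C(C)[C@@H](CC=C(C)C)CCC(=O)Cc1oc(-c2ccc(OCOC)cc2OCOC)cc(=O)c1C(=O)OC | intermediate (not isolated)
26 | 2-[2,4-bis(methoxymethoxy)phenyl]-5,7-dihydroxy-6-[(2S)-5-methyl-2-(prop-1-en-2-yl)hex-4-en-1-yl]-4H-chromen-4-one | C=C(C)[C@@H](CC=C(C)C)Cc1c(O)cc2oc(-c3ccc(OCOC)cc3OCOC)cc(=O)c2c1O | intermediate
27 | CNP0249603.1, 2-(2,4-dihydroxyphenyl)-5,7-dihydroxy-6-[(2S)-5-methyl-2-(prop-1-en-2-yl)hex-4-en-1-yl]-4H-chromen-4-one | C=C(C)[C@@H](CC=C(C)C)Cc1c(O)cc2oc(-c3ccc(O)cc3O)cc(=O)c2c1O | target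

**Totals**
Total step count: 13.
Longest linear sequence: 8 steps (steps 1–6, 12 and 13). The ring B and ring C branch contributes 7 steps (steps 7–11, 12 and 13).

**Steps most likely to fail**

Step 12. Three processes could spoil it.
- The stabilised lateral anion may add too slowly to an unactivated methyl ester.
- The ester may be enolised by the amide base.
- The ring may close through the ketone enolate oxygen instead of through carbon.

The fallback sets out from 13 and 23 and comes back at 26. It separates the two bond formations and uses a stronger acyl donor.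
- Ester 13 would be saponified (LiOH, THF–H2O) to (R)-7-methyl-4-(prop-1-en-2-yl)oct-6-enoic acid F1.
- F1 would be activated with 1,1'-carbonyldiimidazole to (R)-1-(1H-imidazol-1-yl)-7-methyl-4-(prop-1-en-2-yl)oct-6-en-1-one F2.
- Two equivalents of anion 24 (the second serves as base, and the regenerated 23 is recovered) would be C-acylated by F2 at −78 °C. This follows the practice for lateral toluate and enolate anions with acyl imidazoles. Ketone 25 would then be isolated.
- Ring A would be closed in a separate operation under equilibrating conditions (NaH with a little MeOH, THF, 0 → 40 °C). This is the known Claisen cyclisation of 2-(2-oxoalkyl)benzoates to naphthalene-1,3-diols, in which any enol lactone is reopened by alkoxide and drains to the aromatic diol 26.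

Step 11. The enol oxygen may close at the wrong alkyne carbon (5-exo-dig instead of 6-endo-dig). The Michael addition may also be slowed by the electron-rich aryl group. The fallback sets out from 22 and comes back at 23. It replaces the direct oxa-Michael addition by an amine relay.
- Diethylamine (MeCN, rt) would add to the ynone in a conjugate manner to give methyl (E)-2-acetyl-5-[2,4-bis(methoxymethoxy)phenyl]-5-(diethylamino)-3-oxopent-4-enoate F3.
- Warming F3 with pyridinium p-toluenesulfonate in toluene would let the enol oxygen displace the amine by addition–elimination at the same carbon. This path can only give the six-membered ring of 23. It is the method used for chromones and flavones from hydroxyaryl ynones.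

Step 13. Acid-catalysed addition of the C5 or C7 hydroxyl to the protonated isopropenyl group (chroman formation) may compete with acetal cleavage, as may addition of solvent to the alkenes. The fallback sets out from 26 and comes back at 27. It avoids Brønsted acid by exchanging the protecting groups.
- Et3SiOTf with 2,6-lutidine would cap O5 and O7.
- More Et3SiOTf with 2,2'-bipyridyl (CH2Cl2, 0 °C → rt) would convert the two aromatic MOM ethers directly into silyl ethers. The product is 6-[(2S)-5-methyl-2-(prop-1-en-2-yl)hex-4-en-1-yl]-5,7-bis(triethylsilyloxy)-2-[2,4-bis(triethylsilyloxy)phenyl]-4H-chromen-4-one F4.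
- n-Bu4NF buffered with AcOH (THF, 0 °C) would then release all four phenols to give 27.

**Further compounds**
F1 | step 12 | (R)-7-methyl-4-(prop-1-en-2-yl)oct-6-enoic acid | C=C(C)[C@@H](CC=C(C)C)CCC(=O)O
F2 | step 12 | (R)-1-(1H-imidazol-1-yl)-7-methyl-4-(prop-1-en-2-yl)oct-6-en-1-one | C=C(C)[C@@H](CC=C(C)C)CCC(=O)n1ccnc1
F3 | step 11 | methyl (E)-2-acetyl-5-[2,4-bis(methoxymethoxy)phenyl]-5-(diethylamino)-3-oxopent-4-enoate | COC(=O)C(C(C)=O)C(=O)/C=C(/N(CC)CC)c1ccc(OCOC)cc1OCOC
F4 | step 13 | 6-[(2S)-5-methyl-2-(prop-1-en-2-yl)hex-4-en-1-yl]-5,7-bis(triethylsilyloxy)-2-[2,4-bis(triethylsilyloxy)phenyl]-4H-chromen-4-one | C=C(C)[C@@H](CC=C(C)C)Cc1c(O[Si](CC)(CC)CC)cc2oc(-c3ccc(O[Si](CC)(CC)CC)cc3O[Si](CC)(CC)CC)cc(=O)c2c1O[Si](CC)(CC)CC
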